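Watch the ratio of the two products, not their amounts.

| setting | teal | green | Saturday's | Sunday's |
|---|---|---|---|---|
| left-handed substrate | 20 mM | 20 mM | 20 mM | 20 mM |
| right-handed substrate | 20 mM | 20 mM | 20 mM | 20 mM |
| solid reagent | 10 mM | 33 mM | 24.0 mM | 8.00 mM |
| free catalyst | 2.2 mM | 2.2 mM | 2.2 mM | 2.2 mM |
| remark | run made earlier | run made earlier |  |  |
| time |  |  | 1.0 h | 0.50 h |

| run | time / min | left-handed product / % | right-handed product / % |
|---|---|---|---|
| teal | 2.50 | 0.6 | 0 |
| teal | 8.00 | 2.1 | 0 |
| teal | 15.0 | 2.8 | 0.2 |
| teal | 20.0 | 3.7 | 0 |
| teal | 30.0 | 3.7 | 0 |
| green | 6.00 | 1.5 | 0 |
| green | 12.0 | 2.7 | 0 |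
| green | 20.0 | 4.3 | 0.5 |
| green | 25.0 | 4.5 | 0 |
| green | 30.0 | 4.0 | 0 |

(readings scatter by 0.5 percentage points)

- free catalyst is single-handed; left-handed substrate and right-handed substrate are mirror images of each other, charged as a racemate, each of them at the stated concentration
- solid, in amounts per volume of the solution: solid reagent
- steps under discussion: partner + free catalyst + left-handed substrate -> free catalyst + left-handed product; partner + free catalyst + right-handed substrate -> free catalyst + right-handed product; free catalyst -> spent catalyst; solid reagent <-> partner; partner -> decomposed reagent
- at the start none of the solid reagent is in solution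
- an excess is the difference of the two amounts in percent of their sum
- an excess is below zero if the other one leads

1. which one finishes higher in excess of left-handed product over right-handed product ("neither" within 2 percentage points) (Saturday's / Sunday's / neither)
2. excess of left-handed product over right-handed product at the end, Saturday's
3. excess of left-handed product over right-handed product at the end, Sunday's

Summed over the teal and green readings, left-handed product comes to 29.9% and right-handed product to 0.700%. The pooled excess E, the difference of these sums over their total, reads 95.4%, a rough figure with 0.5 percentage points of scatter on each reading. Both product steps use the same partner and free catalyst, so these cancel from the ratio of the two rates, and the ratio of the two step constants times the substrate ratio remains. The highest left-handed reading, 4.5% in the green run, is 9.00% of the left-handed substrate's own charge, so in this reckoning the substrate ratio is frozen near one. This reckoning therefore carries E to both Saturday's and Sunday's flasks.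

The forecast gives neither, with 95% for Saturday's and 95% for Sunday's: “Solid amount and time therefore shouldn't change the excess.”

The simulation gives 97.5% for Saturday's and 97.6% for Sunday's, so the answer is neither, and the forecast held.

    partner + free catalyst + left-handed substrate → free catalyst + left-handed product (k = 68.2 L² mol⁻² s⁻¹)
    partner + free catalyst + right-handed substrate → free catalyst + right-handed product (k = 0.805 L² mol⁻² s⁻¹)
    free catalyst → spent catalyst (k = 8.58 × 10⁻⁴ s⁻¹)
    solid reagent ⇌ partner, rate k4*(cs4 - [partner]) while solid is left; crystals form when [partner] > cs4 (solubility = 15.0 mM, k = 4.89 × 10⁻⁴ s⁻¹)
    partner → decomposed reagent (k = 0.00618 s⁻¹)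

Saturday's flask ends with 6.41% of left-handed product against 4.14% in Sunday's, yet the two excesses lie within 2 points. The left-handed step's constant is 84.7 times the right-handed step's, the selectivity factor, and Saturday's still keeps 87% of its left-handed substrate against 99.8% of its right-handed.

For the neighbour flask, Saturday's with 96 mM of solid reagent, E gives 95.4%. The computed excess there is 97.5%, with 6.42% of left-handed product.

The data were computed from invented constants; scatter was added.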